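The plan rests on cutting ring B of the octalin at C5–C10 and C8–C9. The feature exploited is that the contiguous C8–C9–C10 stereotriad sits on six-membered ring B. In addition, C9 carries C11, which can be a formyl group, and C1–C4 of ring A (C4 = CMe2) can serve as a tether. One enantioselective intramolecular Diels–Alder reaction then closes rings A and B, forms both bonds and sets C5, C8, C9 and C10 from an achiral chain. Its precursor 14 is an acyclic trienal: an (E)-2-methylenal joined through C1–C4 to a (Z,E)-2-silyloxydiene. Afterwards C11 takes up the arene and the C6 oxygen is traded for the C5=C6 alkene.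

Key step: step 8

Numbering:
- Decalin carbons are C1–C10 (C4 = CMe2, C5/C10 ring fusion, C8 = CHMe, C9 quaternary), and C11 is the benzylic carbon.
- Arene carbons are C1′ (bears C11), C2′ (sulfate oxygen), C3′ (formyl), C4′/C5′ (catechol oxygens) and C6′ (H).
- α is the face of H10, C11 and the C8 methyl group; β is the face of the C9 methyl group.

Assumption: the hydrogen sulfates 32 and 33 are handled as sodium salts and are written, like the target, in the protonated form, which a short pass over H+-form resin delivers.

Remark on the chain synthesis: the metathesis precedes the aldol steps because a propenyl ketone would itself be a metathesis partner. C11 stays a methyl ester until the dienol ether is in place because silyl triflate/amine would also enolise a free enal.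

Step 1
Reactants: 1 5-bromopent-1-ene; 2 mesityl oxide
Product: 4 4,4-dimethylnon-8-en-2-one, via pent-4-enylmagnesium bromide 3 (not isolated)
Conditions: Mg, THF, rt; CuI (10 mol%), then 2, THF, −30 to 0 °C; 1 M HCl
Reagents that add atoms: none
Why: Copper-catalysed conjugate addition of a Grignard reagent to a β,β-disubstituted enone: the organocopper species formed from 3 and CuI adds 1,4 rather than 1,2 and so creates quaternary C4 with its two methyl groups and the C1–C3 chain in one operation.

Step 2
Reactants: 4 4,4-dimethylnon-8-en-2-one; 5 methyl methacrylate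
Product: 6 methyl (E)-2,7,7-trimethyl-9-oxodec-2-enoate
Conditions: second-generation Hoveyda–Grubbs catalyst (H2IMes)Cl2Ru(=CH-C6H4-2-O-i-Pr) (3 mol%), 5 (8 equiv), CH2Cl2, 40 °C
Reagents that add atoms: none
Why: Olefin cross-metathesis of a terminal alkene with a 1,1-disubstituted acrylate is a productive pairing that should give the trisubstituted (E)-enoate (ester trans to the chain) for steric reasons, and 4 holds no second alkene that could compete.

Step 3
Reactants: 6 methyl (E)-2,7,7-trimethyl-9-oxodec-2-enoate; 7 acetaldehyde
Product: 9 methyl (E)-11-hydroxy-2,7,7-trimethyl-9-oxododec-2-enoate, via lithium enolate 8 (not isolated)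
Conditions: LiN(i-Pr)2 (1.05 equiv), THF, −78 °C; 7 (1.5 equiv), −78 °C; AcOH
Reagents that add atoms: none
Why: Directed aldol addition: the amide base deprotonates the unhindered methyl group of the ketone faster than the neopentyl C5 methylene or the far less acidic enoate, and enolate 8 adds to acetaldehyde to bring in C7, C8 and the C8 methyl carbon, the new carbinol centre being uncontrolled and erased in step 4.

Step 4
Reactants: 9 methyl (E)-11-hydroxy-2,7,7-trimethyl-9-oxododec-2-enoate
Product: 11 methyl (2E,10E)-2,7,7-trimethyl-9-oxododeca-2,10-dienoate, via mesylate 10 (not isolated)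
Conditions: MsCl (1.5 equiv), Et3N (4 equiv), CH2Cl2, 0 °C to rt
Reagents that add atoms: none
Why: Mesylation followed by E1cB elimination of the β-mesyloxy ketone completes the aldol condensation and should give the conjugated (E)-propenyl ketone, the thermodynamically preferred geometry.

Step 5
Reactants: 11 methyl (2E,10E)-2,7,7-trimethyl-9-oxododeca-2,10-dienoate
Product: 12 methyl (2E,8Z,10E)-2,7,7-trimethyl-9-(triisopropylsilyloxy)dodeca-2,8,10-trienoate
Conditions: TIPSOTf (1.3 equiv), Et3N (2.5 equiv), CH2Cl2, 0 °C to rt
Reagents that add atoms: triisopropylsilyl triflate, CC(C)[Si](C(C)C)(C(C)C)OS(=O)(=O)C(F)(F)F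
Why: Soft enolisation (silyl triflate plus tertiary amine) silylates the ketone oxygen and removes an α′ proton at C5 to give the cross-conjugated 2-silyloxydiene, (Z)-configured because quaternary C4 turns away from the propenyl group, while the enoate is inert to these conditions.

Step 6
Reactants: 12 methyl (2E,8Z,10E)-2,7,7-trimethyl-9-(triisopropylsilyloxy)dodeca-2,8,10-trienoate
Product: 13 (2E,8Z,10E)-2,7,7-trimethyl-9-(triisopropylsilyloxy)dodeca-2,8,10-trien-1-ol
Conditions: i-Bu2AlH (2.5 equiv), CH2Cl2, −78 °C; aq. potassium sodium tartrate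
Reagents that add atoms: none
Why: 1,2-Reduction of the α,β-unsaturated ester with i-Bu2AlH at low temperature gives the allylic alcohol without touching the silyl dienol ether or any alkene geometry.

Step 7
Reactants: 13 (2E,8Z,10E)-2,7,7-trimethyl-9-(triisopropylsilyloxy)dodeca-2,8,10-trien-1-ol
Product: 14 (2E,8Z,10E)-2,7,7-trimethyl-9-(triisopropylsilyloxy)dodeca-2,8,10-trienal
Conditions: MnO2 (activated, 15 equiv), CH2Cl2, rt; used at once
Reagents that add atoms: none
Why: Neutral heterogeneous MnO2 oxidation is selective for the allylic alcohol, keeps the (E)-enal geometry and exposes the dienol ether to neither acid nor base, so the dienophile is unveiled only directly before cyclisation.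

Step 8
Reactants: 14 (2E,8Z,10E)-2,7,7-trimethyl-9-(triisopropylsilyloxy)dodeca-2,8,10-trienal
Product: 15 (1R,2R,4aS,8aR)-1,2,5,5-tetramethyl-4-(triisopropylsilyloxy)-1,2,4a,5,6,7,8,8a-octahydronaphthalene-1-carbaldehyde (trans-fused; terpenoid descriptors 5S,8R,9R,10R; C11 formyl cis to the C8 methyl group and to H10)
Conditions: (S)-3,3-diphenyl-1-(o-tolyl)tetrahydro-1H,3H-pyrrolo[1,2-c][1,3,2]oxazaborole (20 mol%), Tf2NH (18 mol%), CH2Cl2 (0.02 M), −78 to −40 °C; Et3N
Reagents that add atoms: none
Why: Coordination of the formyl oxygen of 14 to the boron atom of the N-protonated oxazaborolidine (backed by a formyl C–H···O contact) turns C9=C10 into a strong acceptor, and the siloxydiene engages it in a single, concerted yet asynchronous [4+2] cycloaddition in which bonding between the electron-rich terminus C5 and the β-carbon C10 runs ahead of C8–C9 bonding, the orientation demanded by both the tether and the polarity of the partners (C6 oxygen para to C9). The closest known reaction types are the Lewis-acid-promoted type 1 intramolecular Diels–Alder reaction of 1,7,9-decatrienals, the enantioselective bicyclisation of trienals with this catalyst family, and its intermolecular additions of 2-silyloxydienes to 2-substituted enals. Ring B is the six-membered ring of the cycloaddition itself and contains both new bonds, whereas ring A closes as a six-membered carbocycle through C5–C10 alone, its C1–C4 tether folding chair-like with help from the geminal methyl groups on C4. C9 and C10 follow suprafacially from the (E)-enal (C9 methyl cis to C1, C11 cis to H10), C8 follows from the (E)-propenyl terminus combined with the formyl-endo orientation (C8 methyl cis to C11), C5 follows from the (Z)-enol ether, whose outward-pointing C4 ends up trans to C1 (trans ring fusion), and the absolute sense comes from the (S)-catalyst, whose phenyl group covers one face of the s-trans enal so that the diene should reach the Re face of C9. The step needs the formyl-endo, trans-fused transition state rather than the methyl-endo, cis-fused one, and a single π-face; the first is favoured by the pronounced endo preference of a Lewis-acid-bound terminal (E)-carbonyl group in decatrienes and by the crowding an endo C9 methyl group would meet beneath the diene core next to the bulky C6 silyloxy group, the second is the task of the catalyst. The triisopropylsilyl group is chosen because it resists the acidic catalyst, which is kept slightly deficient in Tf2NH, and the C5 centre is expendable since step 16 erases it.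

Step 9
Reactants: 16 3,4-bis(benzyloxy)benzaldehyde
Product: 18 3,4-bis(benzyloxy)phenol, via aryl formate 17 (not isolated)
Conditions: mCPBA, CH2Cl2, 0 °C to rt; then K2CO3 (0.2 equiv), MeOH, rt
Reagents that add atoms: mCPBA, O=C(OO)c1cccc(Cl)c1
Why: Baeyer–Villiger (Dakin-type) oxidation: in the electron-rich benzaldehyde the aryl group migrates to oxygen, and methanolysis of formate 17 releases the phenol whose oxygen becomes the C2′ oxygen.

Step 10
Reactants: 18 3,4-bis(benzyloxy)phenol
Product: 19 4,5-bis(benzyloxy)-2-bromophenol
Conditions: NBS (1.0 equiv), MeCN, 0 °C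
Reagents that add atoms: N-bromosuccinimide, O=C1CCC(=O)N1Br
Why: Electrophilic aromatic bromination goes to the position ortho to the free hydroxyl and para to a benzyloxy group, the other ortho site being squeezed between two oxygen substituents.

Step 11
Reactants: 19 4,5-bis(benzyloxy)-2-bromophenol
Product: 20 1,2-bis(benzyloxy)-4-bromo-5-(methoxymethoxy)benzene
Conditions: MOMCl, i-Pr2NEt, CH2Cl2, 0 °C to rt
Reagents that add atoms: chloromethyl methyl ether, COCCl
Why: O-Alkylation of the phenol gives the MOM acetal, which withstands organolithium, radical, fluoride, hydride and pyridine-buffered conditions, stabilises the neighbouring aryllithium by chelation and can later be removed without touching the benzyl ethers.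

Step 12
Reactants: 20 1,2-bis(benzyloxy)-4-bromo-5-(methoxymethoxy)benzene; 15 octalin aldehyde
Product: 24 C11 S-methyl xanthate of the aryl carbinol (both C11 epimers), via aryllithium 21 (not isolated), via lithium C11 alkoxide 22 (not isolated), via lithium xanthate 23 (not isolated)
Conditions: 20 (1.3 equiv), n-BuLi (1.25 equiv), THF, −78 °C; 15, −78 to 0 °C; CS2, 0 °C to rt; MeI, rt
Reagents that add atoms: carbon disulfide, S=C=S; iodomethane, CI
Why: Bromine–lithium exchange, 1,2-addition of the chelation-stabilised aryllithium to the non-enolisable neopentyl aldehyde (the C6 ketone stays masked as its silyl enol ether) and trapping of the alkoxide with CS2 and MeI give the xanthate in one flask, the new C11 centre being uncontrolled and removed in step 13.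

Step 13
Reactants: 24 C11 S-methyl xanthate
Product: 25 (5S,8R,9R,10R)-C11-methylene compound: trans-octalin C6=C7 TIPS enol ether carrying the 4,5-bis(benzyloxy)-2-(methoxymethoxy)benzyl group on C9
Conditions: n-Bu3SnH, AIBN (cat.), toluene, 100 °C
Reagents that add atoms: none
Why: Barton–McCombie deoxygenation: stannyl radical attack on the thiocarbonyl group releases a stabilised benzylic C11 radical that has no alkene within reach and simply abstracts hydrogen from the stannane, under neutral conditions that spare MOM, benzyl and silyl enol ether groups.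

Step 14
Reactants: 25 C11-methylene silyl enol ether
Product: 26 (5S,8R,9R,10R)-C6 ketone (trans-decalone)
Conditions: n-Bu4NF, AcOH (1:1), THF, 0 °C to rt
Reagents that add atoms: none
Why: Fluoride-induced cleavage of the silyl enol ether under acetic acid buffering protonates the enolate at C7 and unveils the C6 ketone without epimerising C5 or touching the ethers.

Step 15
Reactants: 26 C6 ketone
Product: 27 (5S,6S,8R,9R,10R)-C6 axial alcohol (6α-OH, cis to the C8 methyl group, anti to H5)
Conditions: LiAlH4, Et2O, 0 °C; aq. potassium sodium tartrate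
Reagents that add atoms: none
Why: Hydride reduction under steric approach control: the α face of C6 is screened by the syn-axial methyl groups on C4 and C8, so hydride should arrive from the β face and set the C6 hydroxyl axial.

Step 16
Reactants: 27 C6 axial alcohol
Product: 29 (8R,9R,10S)-C5=C6 alkene with the protected benzyl group on C9, via axial chlorosulfite 28 (not isolated)
Conditions: SOCl2 (2 equiv), pyridine, 0 °C
Reagents that add atoms: none
Why: Dehydration by anti-periplanar E2 elimination: H5 and one H7 are both anti to the axial leaving group, and the loose, strain-relieving transition state of an ester wedged between two syn-axial methyl groups should follow the Saytzeff rule and take the tertiary H5, as hindered axial alcohols next to a ring fusion do in the steroid series, which also erases the C5 and C6 centres.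

Step 17
Reactants: 29 C5=C6 alkene (MOM ether)
Product: 30 C2′ phenol: 4,5-bis(benzyloxy)-2-{[(1R,2R,8aS)-1,2,5,5-tetramethyl-1,2,3,5,6,7,8,8a-octahydronaphthalen-1-yl]methyl}phenol
Conditions: p-TsOH·H2O (0.2 equiv), MeOH–CH2Cl2, 35 °C
Reagents that add atoms: none
Why: Acid-catalysed transacetalisation to methanol removes the aryl MOM group under conditions too mild to protonate the hindered trisubstituted alkene or to cleave benzyl ethers.

Step 18
Reactants: 30 C2′ phenol
Product: 31 C3′ aldehyde: 2,3-bis(benzyloxy)-6-hydroxy-5-(octalinylmethyl)benzaldehyde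
Conditions: MgCl2 (3 equiv), Et3N (6 equiv), (CH2O)n (10 equiv), MeCN, 80 °C; aq. citric acid
Reagents that add atoms: paraformaldehyde (as formaldehyde), C=O
Why: Magnesium-mediated ortho-formylation (Casnati–Skattebøl): the magnesium phenoxide delivers formaldehyde only to an ortho carbon, C1′ is blocked so C3′ is the sole site, and a second formaldehyde oxidises the hydroxymethyl intermediate to the aldehyde.

Step 19
Reactants: 31 C3′ aldehyde
Product: 32 dibenzyl ether of the target (C2′ hydrogen sulfate)
Conditions: SO3·pyridine (5 equiv), pyridine, 40 °C; cation-exchange resin (Na+ form)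
Reagents that add atoms: sulfur trioxide–pyridine complex, O=S(=O)([O-])[n+]1ccccc1
Why: O-Sulfation with the SO3·pyridine complex acts on the only free hydroxyl group, excess reagent and gentle warming compensating for its hydrogen bond to the formyl group, and the basic medium protects alkene and sulfate alike.

Step 20
Reactants: 32 dibenzyl ether of the target
Product: 33 target, 2-formyl-3,4-dihydroxy-6-{[(1R,2R,8aS)-1,2,5,5-tetramethyl-1,2,3,5,6,7,8,8a-octahydronaphthalen-1-yl]methyl}phenyl hydrogen sulfate
Conditions: H2 (1 atm), 10% Pd/C, EtOAc–MeOH, rt, stopped at 2 equiv H2; cation-exchange resin (H+ form), 0 °C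
Reagents that add atoms: none
Why: Catalytic hydrogenolysis of aryl benzyl ethers, the usual last step for partially sulfated polyphenols, should be much faster than saturation of the C5=C6 alkene, which is shielded on both faces by the C4 and C9 methyl groups, or reduction of the doubly ortho-substituted, hydrogen-bonded aldehyde, and aryl sulfates are inert to it.

Compound list
1 | 5-bromopent-1-ene | C=CCCCBr | starting material
2 | mesityl oxide (4-methylpent-3-en-2-one) | CC(=O)C=C(C)C | starting material
3 | pent-4-enylmagnesium bromide | C=CCCC[Mg]Br | intermediate (not isolated)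
4 | 4,4-dimethylnon-8-en-2-one | CC(=O)CC(C)(C)CCCC=C | intermediate
5 | methyl methacrylate | C=C(C)C(=O)OC | starting material
6 | methyl (E)-2,7,7-trimethyl-9-oxodec-2-enoate | COC(=O)/C(C)=C/CCCC(C)(C)CC(C)=O | intermediate
7 | acetaldehyde | CC=O | starting material
8 | kinetic lithium enolate of 6 (methyl side) | C=C(O[Li])CC(C)(C)CCC/C=C(\C)C(=O)OC | intermediate (not isolated)
9 | methyl (E)-11-hydroxy-2,7,7-trimethyl-9-oxododec-2-enoate (racemic carbinol) | COC(=O)/C(C)=C/CCCC(C)(C)CC(=O)CC(C)O | intermediate
10 | C11-chain mesylate of 9 | COC(=O)/C(C)=C/CCCC(C)(C)CC(=O)CC(C)OS(C)(=O)=O | intermediate (not isolated)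
11 | methyl (2E,10E)-2,7,7-trimethyl-9-oxododeca-2,10-dienoate | COC(=O)/C(C)=C/CCCC(C)(C)CC(=O)/C=C/C | intermediate
12 | methyl (2E,8Z,10E)-2,7,7-trimethyl-9-(triisopropylsilyloxy)dodeca-2,8,10-trienoate | COC(=O)/C(C)=C/CCCC(C)(C)/C=C(O[Si](C(C)C)(C(C)C)C(C)C)/C=C/C | intermediate
13 | (2E,8Z,10E)-2,7,7-trimethyl-9-(triisopropylsilyloxy)dodeca-2,8,10-trien-1-ol | OC/C(C)=C/CCCC(C)(C)/C=C(O[Si](C(C)C)(C(C)C)C(C)C)/C=C/C | intermediate
14 | (2E,8Z,10E)-2,7,7-trimethyl-9-(triisopropylsilyloxy)dodeca-2,8,10-trienal | O=C/C(C)=C/CCCC(C)(C)/C=C(O[Si](C(C)C)(C(C)C)C(C)C)/C=C/C | intermediate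
15 | (1R,2R,4aS,8aR)-1,2,5,5-tetramethyl-4-(triisopropylsilyloxy)-1,2,4a,5,6,7,8,8a-octahydronaphthalene-1-carbaldehyde | C[C@@H]1C=C(O[Si](C(C)C)(C(C)C)C(C)C)[C@H]2[C@@H](CCCC2(C)C)[C@]1(C)C=O | intermediate
16 | 3,4-bis(benzyloxy)benzaldehyde | O=Cc1ccc(OCc2ccccc2)c(OCc2ccccc2)c1 | starting material
17 | 3,4-bis(benzyloxy)phenyl formate | O=COc1ccc(OCc2ccccc2)c(OCc2ccccc2)c1 | intermediate (not isolated)
18 | 3,4-bis(benzyloxy)phenol | Oc1ccc(OCc2ccccc2)c(OCc2ccccc2)c1 | intermediate
19 | 4,5-bis(benzyloxy)-2-bromophenol | Oc1cc(OCc2ccccc2)c(OCc2ccccc2)cc1Br | intermediate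
20 | 1,2-bis(benzyloxy)-4-bromo-5-(methoxymethoxy)benzene | COCOc1cc(OCc2ccccc2)c(OCc2ccccc2)cc1Br | intermediate
21 | 4,5-bis(benzyloxy)-2-(methoxymethoxy)phenyllithium | COCOc1cc(OCc2ccccc2)c(OCc2ccccc2)cc1[Li] | intermediate (not isolated)
22 | lithium C11 alkoxide from 21 and 15 (C11 epimers) | C[C@@H]1C=C(O[Si](C(C)C)(C(C)C)C(C)C)[C@H]2[C@@H](CCCC2(C)C)[C@]1(C)C(O[Li])c1cc(OCc2ccccc2)c(OCc2ccccc2)cc1OCOC | intermediate (not isolated)
23 | lithium O-(C11) dithiocarbonate (C11 epimers) | C[C@@H]1C=C(O[Si](C(C)C)(C(C)C)C(C)C)[C@H]2[C@@H](CCCC2(C)C)[C@]1(C)C(OC(=S)S[Li])c1cc(OCc2ccccc2)c(OCc2ccccc2)cc1OCOC | intermediate (not isolated)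
24 | O-(C11) S-methyl dithiocarbonate (C11 epimers) | C[C@@H]1C=C(O[Si](C(C)C)(C(C)C)C(C)C)[C@H]2[C@@H](CCCC2(C)C)[C@]1(C)C(OC(=S)SC)c1cc(OCc2ccccc2)c(OCc2ccccc2)cc1OCOC | intermediate
25 | (5S,8R,9R,10R) C11-methylene compound, C6=C7 TIPS enol ether | C[C@@H]1C=C(O[Si](C(C)C)(C(C)C)C(C)C)[C@H]2[C@@H](CCCC2(C)C)[C@]1(C)Cc1cc(OCc2ccccc2)c(OCc2ccccc2)cc1OCOC | intermediate
26 | (5S,8R,9R,10R) C6 ketone, trans-decalone | C[C@@H]1CC(=O)[C@H]2[C@@H](CCCC2(C)C)[C@]1(C)Cc1cc(OCc2ccccc2)c(OCc2ccccc2)cc1OCOC | intermediate
27 | (5S,6S,8R,9R,10R) C6 axial (6α) alcohol | C[C@@H]1C[C@H](O)[C@H]2[C@@H](CCCC2(C)C)[C@]1(C)Cc1cc(OCc2ccccc2)c(OCc2ccccc2)cc1OCOC | intermediate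
28 | C6 axial chlorosulfite of 27 | C[C@@H]1C[C@H](OS(=O)Cl)[C@H]2[C@@H](CCCC2(C)C)[C@]1(C)Cc1cc(OCc2ccccc2)c(OCc2ccccc2)cc1OCOC | intermediate (not isolated)
29 | (8R,9R,10S) C5=C6 alkene, C2′ MOM ether, C4′/C5′ benzyl ethers | C[C@@H]1CC=C2[C@@H](CCCC2(C)C)[C@]1(C)Cc1cc(OCc2ccccc2)c(OCc2ccccc2)cc1OCOC | intermediate
30 | C2′ phenol | C[C@@H]1CC=C2[C@@H](CCCC2(C)C)[C@]1(C)Cc1cc(OCc2ccccc2)c(OCc2ccccc2)cc1O | intermediate
31 | C3′ aldehyde (C2′ phenol, C4′/C5′ benzyl ethers) | C[C@@H]1CC=C2[C@@H](CCCC2(C)C)[C@]1(C)Cc1cc(OCc2ccccc2)c(OCc2ccccc2)c(C=O)c1O | intermediate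
32 | C2′ hydrogen sulfate, C4′/C5′ benzyl ethers | C[C@@H]1CC=C2[C@@H](CCCC2(C)C)[C@]1(C)Cc1cc(OCc2ccccc2)c(OCc2ccccc2)c(C=O)c1OS(=O)(=O)O | intermediate
33 | CNP0115595.2, 2-formyl-3,4-dihydroxy-6-{[(1R,2R,8aS)-1,2,5,5-tetramethyl-1,2,3,5,6,7,8,8a-octahydronaphthalen-1-yl]methyl}phenyl hydrogen sulfate | C[C@@H]1CC=C2[C@@H](CCCC2(C)C)[C@]1(C)Cc1cc(O)c(O)c(C=O)c1OS(=O)(=O)O | target

Total step count: 20.
Longest linear sequence: 17 steps (steps 1–8 and 12–20, from 5-bromopent-1-ene). The arene branch adds steps 9–11.

Steps most likely to fail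

Step 8.
- The α-methyl group may compete with the formyl group for the endo position, which would divert material into the cis-fused series with the wrong C8/C9 relationship.
- The catalyst may discriminate the faces of a β-substituted 2-methylenal poorly, or in the opposite sense, in which case the antipodal catalyst from D-proline applies.
- The acidic catalyst may strip the silyl group and start a racemic background reaction.
- The fallback sets out from 14 and comes back at 15, and it moves stereocontrol from catalysis to resolution. Trienal 14 is cyclised with stoichiometric Me2AlCl (CH2Cl2, −78 °C), a promoter known for endo, trans-fused closure of 2-methyl-substituted trienals, to give 15 as the racemate. NaBH4 reduces it to the neopentyl alcohol F1. Esterification with (S)-O-methylmandelic acid (DCC, DMAP) and chromatographic separation of the two diastereomers give the (S)-O-methylmandelate F2 of the required series. i-Bu2AlH then releases the enantiopure neopentyl alcohol F1, and Dess–Martin periodinane/NaHCO3 returns 15.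

Step 16.
- Proton loss may occur from C7 instead of C5.
- Chloride may substitute at C6.
- The crowded axial hydroxyl may be esterified only sluggishly.
- The fallback sets out from 26 and comes back at 29, and it makes the alkene from the ketone through a carbene. Condensation with TsNHNH2 (EtOH, 60 °C) gives the tosylhydrazone F3. Its sodium salt (NaH, toluene, 110 °C, aprotic Bamford–Stevens conditions) loses sulfinate and nitrogen. The C6 carbene undergoes a 1,2-hydrogen shift, for which the tertiary C5–H is the better migration origin, giving 29.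

Step 20.
- The formyl group may be over-reduced.
- The alkene may migrate or be saturated on the palladium surface.
- Debenzylation of the salt may stall.
- The fallback sets out from 31 and comes back at 33, and it avoids hydrogen altogether by carrying the sulfate as a diester. Phenol 31 is treated with 2,2,2-trichloroethyl chlorosulfate (Et3N, DMAP, THF) to give the trichloroethyl sulfate diester F4. BCl3 with pentamethylbenzene (CH2Cl2, −78 °C) removes both benzyl groups to give the catechol diester F5. Zn with HCO2NH4 (MeOH, rt) then fragments the trichloroethyl group to give 33 after H+ exchange.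

Further compounds
F1 | step 8 | [(1R,2R,4aS,8aR)-1,2,5,5-tetramethyl-4-(triisopropylsilyloxy)-1,2,4a,5,6,7,8,8a-octahydronaphthalen-1-yl]methanol (first racemic, enantiopure after resolution) | C[C@@H]1C=C(O[Si](C(C)C)(C(C)C)C(C)C)[C@H]2[C@@H](CCCC2(C)C)[C@]1(C)CO
F2 | step 8 | (S)-2-methoxy-2-phenylacetate of F1 | C[C@@H]1C=C(O[Si](C(C)C)(C(C)C)C(C)C)[C@H]2[C@@H](CCCC2(C)C)[C@]1(C)COC(=O)[C@@H](OC)c1ccccc1
F3 | step 16 | C6 tosylhydrazone of 26 | C[C@@H]1CC(=NNS(=O)(=O)c3ccc(C)cc3)[C@H]2[C@@H](CCCC2(C)C)[C@]1(C)Cc1cc(OCc2ccccc2)c(OCc2ccccc2)cc1OCOC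
F4 | step 20 | C2′ 2,2,2-trichloroethyl sulfate diester of 31 | C[C@@H]1CC=C2[C@@H](CCCC2(C)C)[C@]1(C)Cc1cc(OCc2ccccc2)c(OCc2ccccc2)c(C=O)c1OS(=O)(=O)OCC(Cl)(Cl)Cl
F5 | step 20 | C2′ 2,2,2-trichloroethyl sulfate diester with free C4′/C5′ catechol | C[C@@H]1CC=C2[C@@H](CCCC2(C)C)[C@]1(C)Cc1cc(O)c(O)c(C=O)c1OS(=O)(=O)OCC(Cl)(Cl)Cl
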